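The two ketones are traced back to vinyl chlorides and the two C5 methyl ethers to phenols. Both aryl C2–CH2 bonds are then cut together, returning each 2-chloroallyl group to the C5 oxygen, and last the C1–C1' biaryl bond is cut to two units of 2,6-dimethoxyphenol (1).
Enabling feature: number each ring C1 (biaryl carbon), C2 (acetonyl), C3 (H), C4–C6 (OMe). C2 then stands para to the oxygen on C5, and both carbons ortho to that oxygen (C4, C6) already carry methoxy, so an allyl group leaving O–C5 can come to rest only on C2.
Forward order: no ring is built. The two bought benzene rings are joined at C1–C1' by Ullmann coupling. The three-carbon arms are attached to O–C5/O–C5' and moved to C2/C2' in one thermal operation, and O-methylation and hydrolysis finish the chains.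
Stereochemistry: the target has no stereocentre. Its only stereoelement is the hindered biaryl axis, which is formed racemic.

Key step: step 6

Assumption: the target SMILES carries no axial descriptor, so the racemic atropisomer pair is taken as the target and no resolution is planned.

Step 1
Reactants: 1 2,6-dimethoxyphenol; 2 benzyl bromide
Product: 3 2-(benzyloxy)-1,3-dimethoxybenzene
Conditions: K2CO3, DMF, rt to 50 °C
Reagents that add atoms: none
Why: Williamson ether synthesis, in which the phenoxide of 1 displaces bromide from the benzylic halide; capping the OH removes its para-directing power before step 2 and shields it during the copper coupling.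

Step 2
Reactants: 3 2-(benzyloxy)-1,3-dimethoxybenzene
Product: 4 2-(benzyloxy)-4-iodo-1,3-dimethoxybenzene
Conditions: NIS (1.0 equiv), CF3CO2H (cat.), MeCN, 0 °C to rt, dark
Reagents that add atoms: N-iodosuccinimide, O=C1CCC(=O)N1I
Why: Electrophilic aromatic iodination with acid-activated NIS; the central benzyloxy group is twisted out of conjugation by its neighbours, so the flanking methoxy groups send iodine to the carbon ortho to one and para to the other, as is usual for 1,2,3-trialkoxybenzenes, and one equivalent of reagent limits double iodination.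

Step 3
Reactants: 4 2-(benzyloxy)-4-iodo-1,3-dimethoxybenzene (two molecules)
Product: 5 3,3'-bis(benzyloxy)-2,2',4,4'-tetramethoxybiphenyl
Conditions: activated Cu bronze (excess), neat, 220 °C, Ar
Reagents that add atoms: none
Why: Classical Ullmann reductive homocoupling of an aryl iodide on copper metal, long used for ortho-alkoxy iodoarenes and tolerant of aryl ethers; only two ortho substituents flank the new C1–C1' bond at this stage.

Step 4
Reactants: 5 3,3'-bis(benzyloxy)-2,2',4,4'-tetramethoxybiphenyl
Product: 6 2,2',4,4'-tetramethoxybiphenyl-3,3'-diol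
Conditions: H2 (1 atm), 10% Pd/C, EtOAc–MeOH, rt
Reagents that add atoms: none
Why: Catalytic hydrogenolysis of benzyl aryl ethers, placed before any chlorine or alkene enters the molecule so that nothing else is reducible.

Step 5
Reactants: 6 2,2',4,4'-tetramethoxybiphenyl-3,3'-diol; 7 2,3-dichloropropene (two molecules)
Product: 8 3,3'-bis(2-chloroallyloxy)-2,2',4,4'-tetramethoxybiphenyl
Conditions: K2CO3, KI (cat.), DMF, 60 °C
Reagents that add atoms: none
Why: Twofold Williamson etherification in which only the allylic C–Cl bond of 7 undergoes SN2 displacement while the vinylic C–Cl bond stays inert, with iodide catalysis (Finkelstein exchange) helping the flanked phenoxides.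

Step 6
Reactants: 8 3,3'-bis(2-chloroallyloxy)-2,2',4,4'-tetramethoxybiphenyl
Product: 14 6,6'-bis(2-chloroallyl)-2,2',4,4'-tetramethoxybiphenyl-3,3'-diol, via first-ring ortho-dienone 9 (not isolated), via first-ring para-dienone 10 (not isolated), via half-rearranged monophenol 11 (not isolated), via second-ring ortho-dienone 12 (not isolated), via second-ring para-dienone 13 (not isolated)
Conditions: PhNEt2 (degassed), 200–210 °C, sealed tube, Ar
Reagents that add atoms: none
Why: This is an aromatic para-Claisen rearrangement run once on each ring: a [3,3] shift carries the 2-chloroallyl group from O–C5 to a methoxy-bearing ortho carbon (C4 is drawn, C6 leads to the same outcome), giving a 6-alkyl-6-methoxycyclohexa-2,4-dienone (9, later 12) with no hydrogen to lose, so a Cope [3,3] shift hands the group on to C2 (10, later 13) and amine-assisted tautomerisation restores the arene (11, finally 14). The closest known reactions are the thermal conversion of allyl 2,6-dimethoxyphenyl ether into 4-allyl-2,6-dimethoxyphenol and the Claisen rearrangement of aryl 2-chloroallyl ethers in N,N-diethylaniline. No ring is closed and no lasting stereocentre is made; the sp3 carbons of 9, 10, 12 and 13 are transient, and the axis, which becomes tetra-ortho-substituted here, forms as a racemate. The step needs delivery to C2 alone, and the substrate secures this because C4 and C6 are blocked, C3 is meta to the oxygen and out of reach of consecutive [3,3] shifts, and either ortho-dienone can pass the group only back to oxygen or on to C2. Since CH2=C(Cl)CH2 maps onto itself on allylic inversion, the arm arrives as ArCH2C(Cl)=CH2, and because it ends para to the OH it cannot close to a 2-methylbenzofuran as ortho products do. The basic solvent takes up traces of HCl, and exclusion of air protects the oxidation-prone 2,6-dimethoxyphenol units of the product.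

Step 7
Reactants: 14 6,6'-bis(2-chloroallyl)-2,2',4,4'-tetramethoxybiphenyl-3,3'-diol
Product: 15 6,6'-bis(2-chloroallyl)-2,2',3,3',4,4'-hexamethoxybiphenyl
Conditions: MeI (excess), K2CO3, acetone, reflux
Reagents that add atoms: iodomethane, CI
Why: Williamson O-methylation of the two flanked phenols with a small electrophile, the same step that converts 4-allyl-2,6-dimethoxyphenol into its trimethyl ether; vinyl chlorides are inert to carbonate base.

Step 8
Reactants: 15 6,6'-bis(2-chloroallyl)-2,2',3,3',4,4'-hexamethoxybiphenyl
Product: 16 1,1'-(4,4',5,5',6,6'-hexamethoxybiphenyl-2,2'-diyl)di(propan-2-one) (CNP0079270.0)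
Conditions: Hg(OAc)2 (2 equiv), 88% aq. HCO2H, rt; 1 M HCl work-up
Reagents that add atoms: water, O
Why: Mercury-assisted hydrolysis of a vinyl chloride, the unmasking familiar from Wichterle-type chloroolefin annulations: divalent mercury activates each 1,1-disubstituted chloroalkene for Markovnikov addition of water at the chlorine-bearing carbon, chloride is expelled to form the carbonyl group and the acidic medium protonates the metal off the terminal carbon, while aryl methyl ethers are inert to formic acid at room temperature.

Compound list
1 | 2,6-dimethoxyphenol | COc1cccc(OC)c1O | starting material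
2 | benzyl bromide | BrCc1ccccc1 | starting material
3 | 2-(benzyloxy)-1,3-dimethoxybenzene | COc1cccc(OC)c1OCc1ccccc1 | intermediate
4 | 2-(benzyloxy)-4-iodo-1,3-dimethoxybenzene (iodine ortho to one OMe, para to the other) | COc1ccc(I)c(OC)c1OCc1ccccc1 | intermediate
5 | 3,3'-bis(benzyloxy)-2,2',4,4'-tetramethoxybiphenyl | COc1ccc(-c2ccc(OC)c(OCc3ccccc3)c2OC)c(OC)c1OCc1ccccc1 | intermediate
6 | 2,2',4,4'-tetramethoxybiphenyl-3,3'-diol | COc1ccc(-c2ccc(OC)c(O)c2OC)c(OC)c1O | intermediate
7 | 2,3-dichloropropene | ClCC(Cl)=C | starting material
8 | 3,3'-bis(2-chloroallyloxy)-2,2',4,4'-tetramethoxybiphenyl | COc1ccc(-c2ccc(OC)c(OCC(Cl)=C)c2OC)c(OC)c1OCC(Cl)=C | intermediate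
9 | 6-(2-chloroallyl)-3-[3-(2-chloroallyloxy)-2,4-dimethoxyphenyl]-2,6-dimethoxycyclohexa-2,4-dien-1-one (first-ring ortho-dienone, drawn for passage through C4; transient sp3 carbon unassigned) | COC1(CC(Cl)=C)C=CC(=C(OC)C1=O)c1ccc(OC)c(OCC(Cl)=C)c1OC | intermediate
10 | 4-(2-chloroallyl)-3-[3-(2-chloroallyloxy)-2,4-dimethoxyphenyl]-2,6-dimethoxycyclohexa-2,5-dien-1-one (first-ring para-dienone; transient sp3 carbon unassigned) | COC1=CC(CC(Cl)=C)C(=C(OC)C1=O)c1ccc(OC)c(OCC(Cl)=C)c1OC | intermediate
11 | 6-(2-chloroallyl)-3'-(2-chloroallyloxy)-2,2',4,4'-tetramethoxybiphenyl-3-ol (half-rearranged monophenol) | COc1cc(CC(Cl)=C)c(-c2ccc(OC)c(OCC(Cl)=C)c2OC)c(OC)c1O | intermediate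
12 | 6-(2-chloroallyl)-3-[6-(2-chloroallyl)-3-hydroxy-2,4-dimethoxyphenyl]-2,6-dimethoxycyclohexa-2,4-dien-1-one (second-ring ortho-dienone, drawn for passage through C4'; transient sp3 carbon unassigned) | COC1(CC(Cl)=C)C=CC(=C(OC)C1=O)c1c(CC(Cl)=C)cc(OC)c(O)c1OC | intermediate
13 | 4-(2-chloroallyl)-3-[6-(2-chloroallyl)-3-hydroxy-2,4-dimethoxyphenyl]-2,6-dimethoxycyclohexa-2,5-dien-1-one (second-ring para-dienone; transient sp3 carbon unassigned) | COC1=CC(CC(Cl)=C)C(=C(OC)C1=O)c1c(CC(Cl)=C)cc(OC)c(O)c1OC | intermediate
14 | 6,6'-bis(2-chloroallyl)-2,2',4,4'-tetramethoxybiphenyl-3,3'-diol (target numbering: chloroallyl on C2/C2', OH on C5/C5'; racemic axis) | COc1cc(CC(Cl)=C)c(-c2c(CC(Cl)=C)cc(OC)c(O)c2OC)c(OC)c1O | intermediate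
15 | 6,6'-bis(2-chloroallyl)-2,2',3,3',4,4'-hexamethoxybiphenyl (racemic axis) | COc1cc(CC(Cl)=C)c(-c2c(CC(Cl)=C)cc(OC)c(OC)c2OC)c(OC)c1OC | intermediate
16 | 1,1'-(4,4',5,5',6,6'-hexamethoxybiphenyl-2,2'-diyl)di(propan-2-one), CNP0079270.0 (racemic axis) | COc1cc(CC(C)=O)c(-c2c(CC(C)=O)cc(OC)c(OC)c2OC)c(OC)c1OC | target

Total step count: 8. Longest linear sequence: 8 steps (1 to 16).

Steps most likely to fail

Step 6. The Cope transfer has to enter the ring carbon next to the biaryl bond, and for the second arm it must build a tetra-ortho-substituted axis. If this slows down, several processes gain ground: reversal to the ether, cleavage of the allyl–oxygen bond, expulsion of methoxy from the blocked dienone and thermal loss of HCl. The fallback reverses the order of events, so that the sigmatropic relay runs on the unhindered monomer and the biaryl bond is made afterwards by oxidative coupling. It sets out from 1 and 7.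
- K2CO3 and catalytic KI in DMF should give 2-(2-chloroallyloxy)-1,3-dimethoxybenzene F1.
- Heating in PhNEt2 at about 200 °C should give 4-(2-chloroallyl)-2,6-dimethoxyphenol F2.
- MeI and K2CO3 should give 5-(2-chloroallyl)-1,2,3-trimethoxybenzene F3.
- Dehydrogenative homocoupling of F3 with the hypervalent iodine reagent PhI(OCOCF3)2 and BF3·OEt2 in CH2Cl2 at −78 to −40 °C is a known reaction of 5-alkyl-1,2,3-trimethoxybenzenes. It joins the carbons ortho to the alkyl group and para to a methoxy group, and it comes back to the route at 15.

Step 8. Three processes may interfere: mercuration of the electron-rich rings at C3–H, capture of the activated chloroalkene by the neighbouring arene instead of water, and acid-promoted aldol closure between the two new acetonyl arms to a seven-membered ring. The fallback exchanges the mask for a 2-methylallyl group, which is opened oxidatively under buffered, mercury-free conditions. It sets out from 6.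
- 3-Chloro-2-methylpropene, K2CO3 and catalytic KI in DMF should give 2,2',4,4'-tetramethoxy-3,3'-bis(2-methylallyloxy)biphenyl F4.
- The same double para-Claisen rearrangement in PhNEt2 at about 200 °C should give 2,2',4,4'-tetramethoxy-6,6'-bis(2-methylallyl)biphenyl-3,3'-diol F5.
- MeI and K2CO3 should give 2,2',3,3',4,4'-hexamethoxy-6,6'-bis(2-methylallyl)biphenyl F6.
- Lemieux–Johnson cleavage (OsO4 cat., NaIO4, 2,6-lutidine, dioxane–H2O, rt) turns each 1,1-disubstituted alkene into the methyl ketone and arrives at 16.

Step 3. The iodide is electron-rich and has no activating ortho group, so hydrodeiodination and stalled coupling may prevail, along with slow thermal loss of the benzyl groups at the temperature needed. The fallback replaces the reductive copper coupling by a cross-coupling of two differently functionalised halves under zerovalent palladium catalysis. It sets out from 4. Half of the material is converted by Miyaura borylation (B2pin2, PdCl2(dppf), KOAc, dioxane, 90 °C) into 2-[3-(benzyloxy)-2,4-dimethoxyphenyl]-4,4,5,5-tetramethyl-1,3,2-dioxaborolane F7. Suzuki–Miyaura coupling of F7 with the other half of 4 (Pd(OAc)2, SPhos, K3PO4, toluene–H2O, 90 °C) comes back to the route at 5.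

Further compounds
F1 | step 6 | 2-(2-chloroallyloxy)-1,3-dimethoxybenzene | COc1cccc(OC)c1OCC(Cl)=C
F2 | step 6 | 4-(2-chloroallyl)-2,6-dimethoxyphenol | COc1cc(CC(Cl)=C)cc(OC)c1O
F3 | step 6 | 5-(2-chloroallyl)-1,2,3-trimethoxybenzene | COc1cc(CC(Cl)=C)cc(OC)c1OC
F4 | step 8 | 2,2',4,4'-tetramethoxy-3,3'-bis(2-methylallyloxy)biphenyl | COc1ccc(-c2ccc(OC)c(OCC(C)=C)c2OC)c(OC)c1OCC(C)=C
F5 | step 8 | 2,2',4,4'-tetramethoxy-6,6'-bis(2-methylallyl)biphenyl-3,3'-diol | COc1cc(CC(C)=C)c(-c2c(CC(C)=C)cc(OC)c(O)c2OC)c(OC)c1O
F6 | step 8 | 2,2',3,3',4,4'-hexamethoxy-6,6'-bis(2-methylallyl)biphenyl | COc1cc(CC(C)=C)c(-c2c(CC(C)=C)cc(OC)c(OC)c2OC)c(OC)c1OC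
F7 | step 3 | 2-[3-(benzyloxy)-2,4-dimethoxyphenyl]-4,4,5,5-tetramethyl-1,3,2-dioxaborolane | COc1ccc(B2OC(C)(C)C(C)(C)O2)c(OC)c1OCc1ccccc1
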